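The rate constants are assumed, and the outcome is calculated.

You cannot get the target in a flask read at 2.0 min by stretching the same flask read at 50 s: target is made from substrate and drained into its isomer over the same catalyst, so the two readings need separate reckoning.

substrate 0.010 M; gas phase 3.5 mM (held); catalyst 0.50 mM; time 2.0 min

    substrate + dissolved gas + catalyst → catalyst + target (k1 = 1100 M⁻² s⁻¹)
    target + catalyst ⇌ isomer of the product + catalyst, rate k2*[catalyst]*[target] forward; the back reaction follows from the equilibrium constant (K2 = 2.0, k2 = 15 M⁻¹ s⁻¹)
    gas phase ⇌ dissolved gas, rate k3*(csat - [dissolved gas]) (k3 = 0.086 s⁻¹, csat = 3.5 mM)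
    substrate + target → side product (k4 = 0.055 M⁻¹ s⁻¹)

- the target standing at 2.0 min, as a percentage of the substrate charged
- concentration of dissolved gas in solution at 2.0 min, in percent of saturation

- a species is counted by the substrate in it: one side product counts as two
- at the start none of the gas is dissolved
- run time (flask): 2.0 min

My reckoning starts with the gas. Transfer runs at 0.086 s⁻¹ and uptake at 0.00550 s⁻¹, the step-one constant times catalyst and substrate, which is slower. So dissolved gas climbs with a lag of 11.6 s, the inverse transfer coefficient, to a share g of saturation, transfer over transfer plus uptake, of 94.0 %, with the substrate taken at its charge. The substrate then decays as a pseudo-first-order species at κ = 0.00181 s⁻¹, over τ, the reading time less the lag: 108 s or 38.4 s.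

The correction is the drain. Target and isomer relax at μ = 0.0112 s⁻¹, the forward constant times catalyst times one plus the inverse equilibrium constant K. Product arriving evenly over τ stands as target in the share f = (1 + K(1 − e^(−μτ))/(μτ))/(1 + K). At 2.0 min this gives 71.9 %, the retained fraction, and at 50 s it gives 87.5 %, because the longer τ exceeds 1/μ = 89.3 s and the shorter falls below it. Leaving out the side product, I get 12.8 % at 2.0 min and 5.87 % at 50 s: time grows 2.40-fold, target 2.18-fold.

The forecast gives 12.4 % of target and 95 % of saturation, the second on the ground that “uptake is slow compared with gas transfer”; its target stands below mine and its saturation above mine.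

The flask gives 12.4 % of target and 94.9 % of saturation at 2.0 min. The relaxation half-life of target and isomer in this flask at 2.0 min, 1.03 min, is shorter than the 2.0 min of the run and longer than the 50 s of the neighbour, the same flask read earlier. Target over target plus isomer stands at 70.7 % in the flask at 2.0 min, against f = 71.9 %, while the neighbour at 50 s, with 5.86 % of target, stands at 86.3 %, against f = 87.5 %.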